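**Plan**

- Last cut: the six benzyl ethers. Before that, ring A is cut at C8–C8a and C4a–C5. Its oxygens on C5, C7 and C8a sit in a 1,3,5 array, so C5–C8 map onto a 1,1,3-trioxygenated butadiene, and the O1–C8a=C4a–C4(=O) unit maps onto the enol-ether double bond of a 2-aryl-2,3-dihydropyran-4-one.
- The dihydropyranone (O1, C2, C3, C4, C4a, C8a) is cut at C2–C3 and O1–C8a into an aryl aldehyde and 1-methoxy-3-(trimethylsilyloxy)butadiene. The biaryl bond C5'–C8'' is cut into an aryl boronate from 5-bromovanillin and 8-iodo-tetra-O-benzylluteolin.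
- Forward order: biaryl bond, then ring C by hetero-Diels–Alder reaction, then a C5 sulfinyl activating group, then ring A by Diels–Alder benzannulation, then hydrogenolysis.
- The only stereocenter, C2 (S), comes from the (S)-BINOL/Ti(OiPr)4-catalysed hetero-Diels–Alder step; later steps are neutral or mildly basic at low temperature and do not touch it.

Key step: step 12

Remark: Ar = 3,4-bis(benzyloxy)-5-[5,7-bis(benzyloxy)-2-(3,4-bis(benzyloxy)phenyl)-4-oxo-4H-chromen-8-yl]phenyl; the biaryl axis, with three ortho oxygen substituents, is assumed to rotate freely, so no atropisomers are counted.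
Remark: (S)-BINOL is assumed to give the (S)-dihydropyranone, by analogy with simple aryl aldehydes; if the sense proved opposite, (R)-BINOL would be used.
Remark: sulfoxide 14 is used as a mixture of sulfur epimers, and the new sp3 centres of 12 and 19 are transient; none of these affect the product.

**Route**

Step 1
Reactants: 1 5-bromovanillin
Product: 2 3-bromo-4,5-dihydroxybenzaldehyde
Conditions: BBr3, CH2Cl2, 0 °C to rt; then H2O
Reagents that add atoms: none
Why: Lewis-acid cleavage of an aryl methyl ether (BBr3 demethylation) is routine for vanillin-type ethers and should leave the aldehyde and aryl bromide intact.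

Step 2
Reactants: 2 3-bromo-4,5-dihydroxybenzaldehyde
Product: 3 3,4-bis(benzyloxy)-5-bromobenzaldehyde
Conditions: BnBr, K2CO3, DMF, 60 °C
Reagents that add atoms: benzyl bromide, BrCc1ccccc1
Why: Williamson ether synthesis on both catechol hydroxyls gives ethers that survive every later step and fall off together at the end.

Step 3
Reactants: 3 3,4-bis(benzyloxy)-5-bromobenzaldehyde
Product: 4 3,4-bis(benzyloxy)-5-(4,4,5,5-tetramethyl-1,3,2-dioxaborolan-2-yl)benzaldehyde
Conditions: bis(pinacolato)diboron, PdCl2(dppf), KOAc, dioxane, 90 °C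
Reagents that add atoms: bis(pinacolato)diboron, CC1(C)OB(OC1(C)C)B1OC(C)(C)C(C)(C)O1
Why: Miyaura borylation of an aryl bromide tolerates the aldehyde and puts boron on the partner that is less prone to protodeboronation.

Step 4
Reactants: 5 luteolin
Product: 6 5,7-bis(benzyloxy)-2-[3,4-bis(benzyloxy)phenyl]-4H-chromen-4-one (tetra-O-benzylluteolin)
Conditions: BnBr (excess), K2CO3, DMF, 80 °C
Reagents that add atoms: benzyl bromide, BrCc1ccccc1
Why: Williamson ether synthesis with excess reagent and heat should also alkylate the hydrogen-bonded 5-OH, whose protection directs the next substitution to C8.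

Step 5
Reactants: 6 tetra-O-benzylluteolin
Product: 7 5,7-bis(benzyloxy)-2-[3,4-bis(benzyloxy)phenyl]-8-iodo-4H-chromen-4-one
Conditions: NIS, TFA (cat.), CH2Cl2/MeCN, 0 °C to rt
Reagents that add atoms: N-iodosuccinimide, O=C1CCC(=O)N1I
Why: Electrophilic aromatic iodination of fully etherified 5,7-dioxygenated flavones goes to C8, which is also less hindered than C6 between two benzyloxy groups.

Step 6
Reactants: 4 aryl pinacol boronate; 7 8-iodo-tetra-O-benzylluteolin
Product: 8 3,4-bis(benzyloxy)-5-[5,7-bis(benzyloxy)-2-(3,4-bis(benzyloxy)phenyl)-4-oxo-4H-chromen-8-yl]benzaldehyde (Ar–CHO)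
Conditions: Pd(OAc)2, SPhos, K3PO4, PhMe/H2O, 90 °C
Reagents that add atoms: none
Why: Suzuki–Miyaura coupling with a dialkylbiarylphosphine ligand is suited to a tri-ortho-substituted biaryl between an aryl iodide and an ortho-alkoxy aryl boronate, as in flavone-8-yl biaryl syntheses.

Step 7
Reactants: 8 biaryl aldehyde Ar–CHO; 9 (E)-1-methoxy-3-(trimethylsilyloxy)buta-1,3-diene
Product: 11 (S)-2-Ar-2,3-dihydro-4H-pyran-4-one, via silyl aldol adduct 10 (not isolated)
Conditions: (S)-BINOL (20 mol%), Ti(OiPr)4 (10 mol%), 4 Å MS, PhMe, −20 °C; then TFA (cat.), CH2Cl2, 0 °C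
Reagents that add atoms: none
Why: In this catalytic enantioselective hetero-Diels–Alder reaction (Mukaiyama aldol then acid-promoted oxa-Michael closure with loss of methoxytrimethylsilane) the chiral titanium BINOLate selects one aldehyde face and so sets C2 as S.

Step 8
Reactants: 11 (S)-2-Ar-2,3-dihydro-4H-pyran-4-one
Product: 13 (S)-2-Ar-5-(phenylthio)-2,3-dihydro-4H-pyran-4-one, via chlorosulfide adduct 12 (not isolated)
Conditions: PhSCl (1.05 equiv), CH2Cl2, −78 °C; then Et3N, −78 to 0 °C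
Reagents that add atoms: benzenesulfenyl chloride, ClSc1ccccc1
Why: Electrophilic α-sulfenylation by addition of the sulfenyl chloride across the enol-ether double bond and base-induced loss of HCl should occur at C5, by far the most nucleophilic alkene carbon in the molecule.

Step 9
Reactants: 13 (S)-2-Ar-5-(phenylthio)-2,3-dihydro-4H-pyran-4-one
Product: 14 (2S)-2-Ar-5-(phenylsulfinyl)-2,3-dihydro-4H-pyran-4-one (both sulfur epimers)
Conditions: mCPBA (1.0 equiv), NaHCO3, CH2Cl2, −78 to −20 °C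
Reagents that add atoms: meta-chloroperoxybenzoic acid, OOC(=O)c1cccc(Cl)c1
Why: Oxidation of a sulfide to the sulfoxide with one equivalent of peracid at low temperature is faster than any reaction of the electron-poor double bonds or the aryl ethers.

Step 10
Reactants: 15 methyl acetoacetate
Product: 16 methyl 3-(trimethylsilyloxy)but-2-enoate (mixture of geometric isomers)
Conditions: TMSCl, Et3N, hexane, rt
Reagents that add atoms: chlorotrimethylsilane, C[Si](C)(C)Cl
Why: O-silylation of the enol of a β-keto ester with TMSCl and a tertiary amine is the standard first stage of the 1,3-bis(silyloxy)diene preparation.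

Step 11
Reactants: 16 methyl 3-(trimethylsilyloxy)but-2-enoate
Product: 18 1-methoxy-1,3-bis(trimethylsilyloxy)buta-1,3-diene, via lithium dienolate 17 (not isolated)
Conditions: LiN(iPr)2 (commercial solution), THF, −78 °C; then TMSCl, −78 °C to rt; distillation
Reagents that add atoms: chlorotrimethylsilane, C[Si](C)(C)Cl
Why: γ-Deprotonation of the silyl enol ether ester and O-silylation of the dienolate is the established silyl ketene acetal route to this diene.

Step 12
Reactants: 14 (2S)-2-Ar-5-(phenylsulfinyl)-2,3-dihydro-4H-pyran-4-one; 18 1-methoxy-1,3-bis(trimethylsilyloxy)buta-1,3-diene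
Product: 21 (2S)-2-Ar-5,7-dihydroxychroman-4-one, via cis-fused cycloadduct 19 (not isolated), via 7-O-trimethylsilyl flavanone 20 (not isolated)
Conditions: 18 (4 equiv), PhMe, 90 °C, sealed tube; then 1 M HCl, THF, 0 °C
Reagents that add atoms: none
Why: Proposed new method: the electron-rich diene 18 should bond through its CH2 terminus to C6 of the sulfinyl enone (the β-carbon, future C8a) and through its ketene acetal carbon to C5 (future C4a) in an asynchronous [4+2] cycloaddition; the cis-fused adduct 19 then loses benzenesulfenic acid by thermal syn elimination using its only β-hydrogen, H8a, which is necessarily cis to sulfur, and loses methoxytrimethylsilane from the C5 ketal, so that ring A tautomerises to the 5-hydroxy-7-silyloxy arene 20, and acid work-up frees the 7-OH. The closest known reactions are Diels–Alder/aromatisation sequences of 1,1,3-trioxygenated butadienes with haloquinones and 3-acylchromones and the cycloaddition/sulfoxide-elimination benzannulation of sulfinyl quinones and α-sulfinyl enones; a 2,3-dihydropyran-4-one has not been used as the dienophile in this way. Ring A closes by intermolecular [4+2] cycloaddition, forming C8–C8a and C4a–C5 in one operation. No lasting stereocenter is made, since the ring-fusion and C5 centres of 19 disappear on aromatisation, and C2 is not involved because the conditions are neutral and thermal. Regioselectivity rests on matching the nucleophilic diene terminus with the enone β-carbon, which the sulfinyl group reinforces; a sulfoxide is preferred to a halogen because a C4a halogen would lie cis to H8a and could not leave by anti elimination, whereas the sulfoxide needs exactly this syn geometry. The required chemoselectivity is cycloaddition instead of Michael addition followed by β-elimination of O1 and opening of ring C, and it is sought by leaving out Lewis acids and fluoride.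

Step 13
Reactants: 21 (2S)-2-Ar-5,7-dihydroxychroman-4-one
Product: 22 (2S)-2-{3,4-dihydroxy-5-[2-(3,4-dihydroxyphenyl)-5,7-dihydroxy-4-oxo-4H-chromen-8-yl]phenyl}-5,7-dihydroxychroman-4-one (CNP0224656.1)
Conditions: H2 (1 atm), 10% Pd/C (palladium on carbon), THF/MeOH, rt
Reagents that add atoms: none
Why: Catalytic hydrogenolysis of aryl benzyl ethers is neutral, so C2 should keep its configuration, and it should be much faster than reduction of the flavone double bond or the chromanone carbonyl.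

**Compound list**

1 | 5-bromovanillin | COc1cc(C=O)cc(Br)c1O | starting material
2 | 3-bromo-4,5-dihydroxybenzaldehyde | O=Cc1cc(O)c(O)c(Br)c1 | intermediate
3 | 3,4-bis(benzyloxy)-5-bromobenzaldehyde | O=Cc1cc(OCc2ccccc2)c(OCc2ccccc2)c(Br)c1 | intermediate
4 | 3,4-bis(benzyloxy)-5-(4,4,5,5-tetramethyl-1,3,2-dioxaborolan-2-yl)benzaldehyde | O=Cc1cc(OCc2ccccc2)c(OCc2ccccc2)c(B2OC(C)(C)C(C)(C)O2)c1 | intermediate
5 | luteolin | O=c1cc(-c2ccc(O)c(O)c2)oc2cc(O)cc(O)c12 | starting material
6 | 5,7-bis(benzyloxy)-2-[3,4-bis(benzyloxy)phenyl]-4H-chromen-4-one | O=c1cc(-c2ccc(OCc3ccccc3)c(OCc3ccccc3)c2)oc2cc(OCc3ccccc3)cc(OCc3ccccc3)c12 | intermediate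
7 | 5,7-bis(benzyloxy)-2-[3,4-bis(benzyloxy)phenyl]-8-iodo-4H-chromen-4-one | O=c1cc(-c2ccc(OCc3ccccc3)c(OCc3ccccc3)c2)oc2c(I)c(OCc3ccccc3)cc(OCc3ccccc3)c12 | intermediate
8 | 3,4-bis(benzyloxy)-5-[5,7-bis(benzyloxy)-2-(3,4-bis(benzyloxy)phenyl)-4-oxo-4H-chromen-8-yl]benzaldehyde (Ar–CHO) | O=Cc1cc(OCc2ccccc2)c(OCc2ccccc2)c(-c2c(OCc3ccccc3)cc(OCc3ccccc3)c3c(=O)cc(-c4ccc(OCc5ccccc5)c(OCc5ccccc5)c4)oc23)c1 | intermediate
9 | (E)-1-methoxy-3-(trimethylsilyloxy)buta-1,3-diene | CO/C=C/C(=C)O[Si](C)(C)C | starting material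
10 | (S,E)-5-Ar-1-methoxy-5-(trimethylsilyloxy)pent-1-en-3-one | CO/C=C/C(=O)C[C@@H](c2cc(OCc3ccccc3)c(OCc3ccccc3)c(-c3c(OCc4ccccc4)cc(OCc4ccccc4)c4c(=O)cc(-c5ccc(OCc6ccccc6)c(OCc6ccccc6)c5)oc34)c2)O[Si](C)(C)C | intermediate
11 | (S)-2-Ar-2,3-dihydro-4H-pyran-4-one | O=C1C[C@@H](c2cc(OCc3ccccc3)c(OCc3ccccc3)c(-c3c(OCc4ccccc4)cc(OCc4ccccc4)c4c(=O)cc(-c5ccc(OCc6ccccc6)c(OCc6ccccc6)c5)oc34)c2)OC=C1 | intermediate
12 | (2S)-2-Ar-6-chloro-5-(phenylthio)tetrahydro-4H-pyran-4-one (C5 and C6 undefined) | O=C1C[C@@H](c2cc(OCc3ccccc3)c(OCc3ccccc3)c(-c3c(OCc4ccccc4)cc(OCc4ccccc4)c4c(=O)cc(-c5ccc(OCc6ccccc6)c(OCc6ccccc6)c5)oc34)c2)OC(Cl)C1Sc1ccccc1 | intermediate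
13 | (S)-2-Ar-5-(phenylthio)-2,3-dihydro-4H-pyran-4-one | O=C1C[C@@H](c2cc(OCc3ccccc3)c(OCc3ccccc3)c(-c3c(OCc4ccccc4)cc(OCc4ccccc4)c4c(=O)cc(-c5ccc(OCc6ccccc6)c(OCc6ccccc6)c5)oc34)c2)OC=C1Sc1ccccc1 | intermediate
14 | (2S)-2-Ar-5-(phenylsulfinyl)-2,3-dihydro-4H-pyran-4-one (sulfur epimers) | O=C1C[C@@H](c2cc(OCc3ccccc3)c(OCc3ccccc3)c(-c3c(OCc4ccccc4)cc(OCc4ccccc4)c4c(=O)cc(-c5ccc(OCc6ccccc6)c(OCc6ccccc6)c5)oc34)c2)OC=C1S(=O)c1ccccc1 | intermediate
15 | methyl acetoacetate | CC(=O)CC(=O)OC | starting material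
16 | methyl 3-(trimethylsilyloxy)but-2-enoate (geometry undefined) | COC(=O)C=C(C)O[Si](C)(C)C | intermediate
17 | lithium 1-methoxy-3-(trimethylsilyloxy)buta-1,3-dien-1-olate | COC([O-])=CC(=C)O[Si](C)(C)C.[Li+] | intermediate
18 | 1-methoxy-1,3-bis(trimethylsilyloxy)buta-1,3-diene (ketene acetal geometry undefined) | COC(O[Si](C)(C)C)=CC(=C)O[Si](C)(C)C | intermediate
19 | (2S)-2-Ar-5-methoxy-4a-(phenylsulfinyl)-5,7-bis(trimethylsilyloxy)-2,3,4a,5,8,8a-hexahydro-4H-chromen-4-one (cis ring fusion, other new centres undefined) | O=C1C[C@@H](c2cc(OCc3ccccc3)c(OCc3ccccc3)c(-c3c(OCc4ccccc4)cc(OCc4ccccc4)c4c(=O)cc(-c5ccc(OCc6ccccc6)c(OCc6ccccc6)c5)oc34)c2)OC2CC(O[Si](C)(C)C)=CC(OC)(O[Si](C)(C)C)C12S(=O)c1ccccc1 | intermediate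
20 | (2S)-2-Ar-5-hydroxy-7-(trimethylsilyloxy)chroman-4-one | O=C1C[C@@H](c2cc(OCc3ccccc3)c(OCc3ccccc3)c(-c3c(OCc4ccccc4)cc(OCc4ccccc4)c4c(=O)cc(-c5ccc(OCc6ccccc6)c(OCc6ccccc6)c5)oc34)c2)Oc2cc(O[Si](C)(C)C)cc(O)c21 | intermediate
21 | (2S)-2-Ar-5,7-dihydroxychroman-4-one | O=C1C[C@@H](c2cc(OCc3ccccc3)c(OCc3ccccc3)c(-c3c(OCc4ccccc4)cc(OCc4ccccc4)c4c(=O)cc(-c5ccc(OCc6ccccc6)c(OCc6ccccc6)c5)oc34)c2)Oc2cc(O)cc(O)c21 | intermediate
22 | (2S)-2-{3,4-dihydroxy-5-[2-(3,4-dihydroxyphenyl)-5,7-dihydroxy-4-oxo-4H-chromen-8-yl]phenyl}-5,7-dihydroxychroman-4-one | O=C1C[C@@H](c2cc(O)c(O)c(-c3c(O)cc(O)c4c(=O)cc(-c5ccc(O)c(O)c5)oc34)c2)Oc2cc(O)cc(O)c21 | target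

**Step count and risks**

Total steps: 13. Longest linear sequence: 9 steps (1, 2, 3, 6, 7, 8, 9, 12, 13).

Step 12. The diene may add in Michael fashion, after which the enolate expels O1 and ring C opens. The sulfoxide may also be silylated by the ketene acetal, or the push-pull alkene may react too slowly before the diene decomposes. The fallback uses known chemistry, sets out from aldehyde 8 and returns at target 22. Purchased 1-[2,4-bis(benzyloxy)-6-hydroxyphenyl]ethanone is C-carboxylated through its dilithio derivative (LiN(SiMe3)2, then di-tert-butyl dicarbonate) to tert-butyl 3-[2,4-bis(benzyloxy)-6-hydroxyphenyl]-3-oxopropanoate F1. Knoevenagel condensation of this ester with 8 (piperidinium acetate, PhMe, 4 Å MS) should give the alkylidene β-keto ester F2. A quinine- or quinidine-derived bifunctional thiourea, the pseudoenantiomer that gives 2S, then catalyses the 6-endo oxa-Michael closure to the tert-butyl (2S)-flavanone-3-carboxylate F3. TsOH in warm toluene removes the ester group by loss of isobutene and carbon dioxide to give the (2S)-octa-O-benzyl flavanone F4. Hydrogenolysis under the conditions of step 13 gives 22.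

Step 7. Enantioselectivity or turnover may be poor because the flavone carbonyl and the ether oxygens compete for titanium, and the 5-O-benzyl group may be partly lost in the acid treatment. The fallback sets out from 8 and returns at 11. A direct aldol addition of 4-(trimethylsilyl)but-3-yn-2-one to 8, catalysed by Et2Zn and the ProPhenol ligand antipode that gives the S carbinol, should give the (S)-β-hydroxy ynone F5. K2CO3 in methanol removes the silyl group and adds methanol to the ynone, giving the (S,E)-hydroxy methoxy enone F6. Catalytic TFA in CH2Cl2 then closes this to 11 with loss of methanol.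

Step 8. Sulfenylation may compete at C6 of the luteolin ring A or at C3 of the flavone, or a second sulfenylation may follow. The fallback sets out from 11 and returns at 13. Iodine and pyridine in CH2Cl2 act by conjugate addition of pyridine at the unsubstituted C6, iodination and elimination, a path closed to the 2-aryl flavone, and should give the (S)-5-iodo enone F7. C–S coupling with thiophenol (Pd2(dba)3, Xantphos, iPr2NEt, dioxane, 80 °C) then gives 13.

**Further compounds**

F1 | step 12 | tert-butyl 3-[2,4-bis(benzyloxy)-6-hydroxyphenyl]-3-oxopropanoate | CC(C)(C)OC(=O)CC(=O)c1c(O)cc(OCc2ccccc2)cc1OCc1ccccc1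
F2 | step 12 | tert-butyl 3-Ar-2-[2,4-bis(benzyloxy)-6-hydroxybenzoyl]prop-2-enoate (geometry undefined) | CC(C)(C)OC(=O)C(=Cc1cc(OCc2ccccc2)c(OCc2ccccc2)c(-c2c(OCc3ccccc3)cc(OCc3ccccc3)c3c(=O)cc(-c4ccc(OCc5ccccc5)c(OCc5ccccc5)c4)oc23)c1)C(=O)c1c(O)cc(OCc2ccccc2)cc1OCc1ccccc1
F3 | step 12 | tert-butyl (2S)-2-Ar-5,7-bis(benzyloxy)-4-oxochromane-3-carboxylate (C3 undefined) | O=C1C(C(=O)OC(C)(C)C)[C@@H](c2cc(OCc3ccccc3)c(OCc3ccccc3)c(-c3c(OCc4ccccc4)cc(OCc4ccccc4)c4c(=O)cc(-c5ccc(OCc6ccccc6)c(OCc6ccccc6)c5)oc34)c2)Oc2cc(OCc3ccccc3)cc(OCc3ccccc3)c21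
F4 | step 12 | (2S)-2-Ar-5,7-bis(benzyloxy)chroman-4-one | O=C1C[C@@H](c2cc(OCc3ccccc3)c(OCc3ccccc3)c(-c3c(OCc4ccccc4)cc(OCc4ccccc4)c4c(=O)cc(-c5ccc(OCc6ccccc6)c(OCc6ccccc6)c5)oc34)c2)Oc2cc(OCc3ccccc3)cc(OCc3ccccc3)c21
F5 | step 7 | (S)-1-Ar-1-hydroxy-5-(trimethylsilyl)pent-4-yn-3-one | C[Si](C)(C)C#CC(=O)C[C@@H](c2cc(OCc3ccccc3)c(OCc3ccccc3)c(-c3c(OCc4ccccc4)cc(OCc4ccccc4)c4c(=O)cc(-c5ccc(OCc6ccccc6)c(OCc6ccccc6)c5)oc34)c2)O
F6 | step 7 | (S,E)-5-Ar-5-hydroxy-1-methoxypent-1-en-3-one | CO/C=C/C(=O)C[C@@H](c2cc(OCc3ccccc3)c(OCc3ccccc3)c(-c3c(OCc4ccccc4)cc(OCc4ccccc4)c4c(=O)cc(-c5ccc(OCc6ccccc6)c(OCc6ccccc6)c5)oc34)c2)O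
F7 | step 8 | (S)-2-Ar-5-iodo-2,3-dihydro-4H-pyran-4-one | O=C1C[C@@H](c2cc(OCc3ccccc3)c(OCc3ccccc3)c(-c3c(OCc4ccccc4)cc(OCc4ccccc4)c4c(=O)cc(-c5ccc(OCc6ccccc6)c(OCc6ccccc6)c5)oc34)c2)OC=C1I
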